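**Plan**

1. Lignan numbering is used: oxolane O–C7(aryl)–C8(C9H2OH)–C8'(C7'H(OH)aryl)–C9'H2. The target is (7S,8S,7'S,8'S), and all three ring substituents are cis. The chain C7–C8–C8'–C7' has like-configured oxygenated ends, so it maps onto a 1,4-diarylbut-2-yne-1,4-diol. C9 and C9' are one-carbon branches on its two inner atoms, that is, the two halves of one ethylene molecule.
2. Retrosynthetic cuts, in order: the aryl benzyl ethers; C9–OH and C8–H (back to an exocyclic alkene C8=C9); the ring bond O–C9'; C9'–OH and C8'–H (back to C8'=C9'); C8=C9 and C8'=C9' together (alkyne C8≡C8' plus ethylene); C7–C8 and C7'–C8' (acetylide plus aldehyde, twice).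
3. Forward: aldehyde, acetylene unit and aldehyde are joined to the C2-symmetric ynediol bis-silyl ether. Enyne metathesis then installs C9 and C9'. The two alkenes are used one after the other, and the only ring (the oxolane) closes between these two events by 5-exo-tet displacement.
4. Stereochemistry: C7 and C7' come from two (S)-BINOL/Ti(OiPr)4-controlled alkynylations. C8' comes from C7' through acyclic anti-selective 9-BBN addition. C8 comes from the ring, because 9-BBN adds on the face opposite the two cis substituents.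
5. Using the alkenes one at a time avoids a tetraol in which C9–OH would compete with C7–OH for C9'. It lets the ring close before it is crowded, and no Lewis acid touches the epimerisable all-cis benzylic ether.

Key step: step 6

Abbreviations: Ar = 4-(benzyloxy)-3-methoxyphenyl; TBS = tert-butyldimethylsilyl; Ms = methanesulfonyl.

Assumption: (S)-BINOL/Ti(OiPr)4 delivers zinc acetylides to the Si face of aryl aldehydes. The R/S changes at C7 and C7' along the route (4 to 5, 6 to 8, 11 to 13) are changes of CIP ranking only; no bond at these centres is broken.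

Step 1
Reactants: 1 O-benzylvanillin; 2 trimethylsilylacetylene
Product: 4 (1R)-1-Ar-3-(trimethylsilyl)prop-2-yn-1-ol, via ethylzinc acetylide 3 (not isolated)
Conditions: 2, ZnEt2, Cy2NH (cat.), (S)-BINOL (20 mol %), Et2O, rt; Ti(OiPr)4 (1 equiv); then 1, rt
Reagents that add atoms: diethylzinc, CC[Zn]CC (zinc and ethyl stay only in 3)
Why: Catalytic asymmetric alkynylation of an aryl aldehyde with an alkynylzinc under BINOL–Ti(OiPr)4 control is a broadly used reaction type, and Si-face delivery should set the first carbinol centre as R.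

Step 2
Reactants: 4 (1R)-1-Ar-3-(trimethylsilyl)prop-2-yn-1-ol
Product: 5 (1S)-1-Ar-prop-2-yn-1-ol
Conditions: K2CO3 (cat.), MeOH, rt
Reagents that add atoms: none
Why: Base-catalysed protodesilylation of an alkynylsilane by methanol cleaves only the C–Si bond and leaves the benzyl ether and the carbinol centre untouched.

Step 3
Reactants: 5 (1S)-1-Ar-prop-2-yn-1-ol
Product: 6 (1S)-1-Ar-prop-2-yn-1-yl TBS ether
Conditions: TBSCl, imidazole, DMF, rt
Reagents that add atoms: tert-butyldimethylsilyl chloride, CC(C)(C)[Si](C)(C)Cl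
Why: Standard O-silylation under non-acidic conditions masks the alcohol against ZnEt2 without risk of ionisation at the electron-rich propargylic benzylic carbon.

Step 4
Reactants: 6 (1S)-1-Ar-prop-2-yn-1-yl TBS ether; 1 O-benzylvanillin
Product: 8 (1R,4R)-1,4-di-Ar-4-(TBSO)but-2-yn-1-ol, via ethylzinc acetylide 7 (not isolated)
Conditions: 6 (1.3 equiv), ZnEt2, Cy2NH (cat.), (S)-BINOL (20 mol %), Et2O, rt; Ti(OiPr)4 (1 equiv); then 1, rt
Reagents that add atoms: diethylzinc, CC[Zn]CC (zinc and ethyl stay only in 7)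
Why: The same catalyst-controlled asymmetric alkynylation sets the second carbinol with the same sense, because the existing centre lies four atoms away across the linear alkyne and hardly interferes; the minor enantiomer of 6 ends up mainly in the separable unlike diastereomer, which should raise the optical purity of 8.

Step 5
Reactants: 8 (1R,4R)-1,4-di-Ar-4-(TBSO)but-2-yn-1-ol
Product: 9 (1R,4R)-1,4-di-Ar-1,4-bis(TBSO)but-2-yne
Conditions: TBSCl, imidazole, DMF, rt to 40 °C
Reagents that add atoms: tert-butyldimethylsilyl chloride, CC(C)(C)[Si](C)(C)Cl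
Why: O-silylation of the second propargylic alcohol restores C2 symmetry and gives a precursor with no acidic or ionisable group.

Step 6
Reactants: 9 (1R,4R)-1,4-di-Ar-1,4-bis(TBSO)but-2-yne; 10 ethylene
Product: 11 (1R,4R)-1,4-di-Ar-1,4-bis(TBSO)-2,3-dimethylidenebutane
Conditions: RuCl2(H2IMes)(PCy3)(=CHPh) (second-generation Grubbs catalyst, 10 mol %), ethylene (4 atm), toluene, 80 °C
Reagents that add atoms: none
Why: Ethylene first turns the benzylidene precatalyst into Ru=CH2; this cycloadds to C8≡C8' and the ruthenacyclobutene ring-opens to a vinylcarbene in which C8=C9 already exists, after which cycloaddition of ethylene and cycloreversion create C8'=C9' and return Ru=CH2. The closest known reaction type is ethylene–alkyne cross enyne metathesis, which is established for internal alkynes with propargylic acetates, ethers and silyl ethers. No ring closes and no stereocentre is formed, and C7 and C7' never belong to a metallacycle, so their configuration should be retained. Both orientations of the first cycloaddition lead to the same diene because alkyne and alkene are each symmetric, so no regiochemical question arises. The selectivity needed is capture of the hindered vinylcarbene by ethylene rather than by a second alkyne or by product diene, which the ethylene pressure and the flanked 1,1-disubstituted alkenes of 11 should secure. Silyl ethers are preferred to esters because they do not ionise at the doubly activated C7 and C7' positions, cannot migrate to the primary alcohol of step 7 and serve as the masked nucleophile of step 9.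

Step 7
Reactants: 11 (1R,4R)-1,4-di-Ar-1,4-bis(TBSO)-2,3-dimethylidenebutane
Product: 13 (2S)-2-[(S)-Ar(TBSO)methyl]-3-[(S)-Ar(TBSO)methyl]but-3-en-1-ol, via mono-9-BBN adduct 12 (not isolated)
Conditions: 9-BBN (1.0 equiv), THF, 0 °C to rt; then NaOH, H2O2, 0 °C
Reagents that add atoms: 9-borabicyclo[3.3.1]nonane, B1C2CCCC1CCC2 (boron stays only in 12); hydrogen peroxide, OO
Why: In this hydroboration–oxidation boron goes to terminal C9', and in the reactive rotamer C7'–H lies next to the methylene, the silyloxy group points outward and the aryl group covers one face, so hydrogen should reach C8' anti to the aryl group and give the anti (7'S,8'S) relation known for 9-BBN with 2-substituted allylic silyl ethers; the two alkenes of 11 are homotopic and give the same product, and the surviving alkene, now flanked by two branched sp3 carbons, should react more slowly.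

Step 8
Reactants: 13 (2S)-2-[(S)-Ar(TBSO)methyl]-3-[(S)-Ar(TBSO)methyl]but-3-en-1-ol
Product: 14 methanesulfonate of 13
Conditions: MsCl, Et3N, CH2Cl2, 0 °C
Reagents that add atoms: methanesulfonyl chloride, CS(=O)(=O)Cl
Why: Sulfonylation of the only free, primary hydroxyl group turns C9' into the electrophile while both benzylic oxygens remain silylated.

Step 9
Reactants: 14 methanesulfonate of 13
Product: 16 (S)-Ar[(3S,5S)-5-Ar-4-methylideneoxolan-3-yl]methanol, via diol mesylate 15 (not isolated)
Conditions: TBAF (3 equiv), THF, 0 °C to rt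
Reagents that add atoms: none
Why: Fluoride desilylation is followed by an intramolecular Williamson ether synthesis in which O–C7 displaces the primary mesylate at C9' (5-exo-tet); no bond at a stereocentre breaks, no C9 hydroxyl exists yet to compete, the alternative 4-exo closure from O–C7' is far slower, and the resulting 2,4-cis oxolane with an sp2 carbon between the substituents is unstrained.

Step 10
Reactants: 16 (S)-Ar[(3S,5S)-5-Ar-4-methylideneoxolan-3-yl]methanol
Product: 18 (S)-Ar[(3S,4S,5S)-5-Ar-4-(hydroxymethyl)oxolan-3-yl]methanol, via bis-9-BBN adduct 17 (not isolated)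
Conditions: 9-BBN (3 equiv), THF, rt to 40 °C; then NaOH, H2O2, 0 °C
Reagents that add atoms: 9-borabicyclo[3.3.1]nonane, B1C2CCCC1CCC2 (boron stays only in 17); hydrogen peroxide, OO
Why: In this hydroboration–oxidation of an exocyclic methylene the aryl group on C7 and the side chain on C8' both stand on the same ring face, so 9-BBN should deliver hydrogen to C8 from the open face and push C9 to the crowded one, giving the all-cis (8S) centre under kinetic control; the free C7' hydroxyl only forms a borinate that the oxidation cleaves.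

Step 11
Reactants: 18 (S)-Ar[(3S,4S,5S)-5-Ar-4-(hydroxymethyl)oxolan-3-yl]methanol
Product: 19 target CNP0236765.9
Conditions: H2 (1 atm), 10% Pd/C, EtOAc–EtOH, rt, stopped after two equivalents of H2
Reagents that add atoms: none
Why: In catalytic hydrogenolysis under neutral conditions aryl benzyl ethers are cleaved faster than the secondary benzylic C7–O and C7'–O bonds, so both phenols should be freed without touching a stereocentre.

**Compound list**

1 | 4-(benzyloxy)-3-methoxybenzaldehyde (O-benzylvanillin) | COc1cc(C=O)ccc1OCc1ccccc1 | starting material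
2 | ethynyltrimethylsilane | C#C[Si](C)(C)C | starting material
3 | ethyl[(trimethylsilyl)ethynyl]zinc | CC[Zn]C#C[Si](C)(C)C | intermediate
4 | (1R)-1-[4-(benzyloxy)-3-methoxyphenyl]-3-(trimethylsilyl)prop-2-yn-1-ol | COc1cc([C@@H](O)C#C[Si](C)(C)C)ccc1OCc1ccccc1 | intermediate
5 | (1S)-1-[4-(benzyloxy)-3-methoxyphenyl]prop-2-yn-1-ol | COc1cc([C@@H](O)C#C)ccc1OCc1ccccc1 | intermediate
6 | tert-butyl{[(1S)-1-[4-(benzyloxy)-3-methoxyphenyl]prop-2-yn-1-yl]oxy}dimethylsilane | COc1cc([C@@H](O[Si](C)(C)C(C)(C)C)C#C)ccc1OCc1ccccc1 | intermediate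
7 | ethylzinc acetylide of 6 | COc1cc([C@@H](O[Si](C)(C)C(C)(C)C)C#C[Zn]CC)ccc1OCc1ccccc1 | intermediate
8 | (1R,4R)-1,4-bis[4-(benzyloxy)-3-methoxyphenyl]-4-[(tert-butyldimethylsilyl)oxy]but-2-yn-1-ol | COc1cc([C@@H](O[Si](C)(C)C(C)(C)C)C#C[C@H](O)c2ccc(OCc3ccccc3)c(OC)c2)ccc1OCc1ccccc1 | intermediate
9 | (1R,4R)-1,4-bis[4-(benzyloxy)-3-methoxyphenyl]-1,4-bis[(tert-butyldimethylsilyl)oxy]but-2-yne | COc1cc([C@@H](O[Si](C)(C)C(C)(C)C)C#C[C@H](O[Si](C)(C)C(C)(C)C)c2ccc(OCc3ccccc3)c(OC)c2)ccc1OCc1ccccc1 | intermediate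
10 | ethylene | C=C | starting material
11 | (1R,4R)-1,4-bis[4-(benzyloxy)-3-methoxyphenyl]-1,4-bis[(tert-butyldimethylsilyl)oxy]-2,3-dimethylidenebutane | COc1cc([C@@H](O[Si](C)(C)C(C)(C)C)C(=C)C(=C)[C@H](O[Si](C)(C)C(C)(C)C)c2ccc(OCc3ccccc3)c(OC)c2)ccc1OCc1ccccc1 | intermediate
12 | C9'-(9-borabicyclo[3.3.1]nonan-9-yl) mono-adduct of 11 | COc1cc([C@@H](O[Si](C)(C)C(C)(C)C)[C@H](CB2C3CCCC2CCC3)C(=C)[C@H](O[Si](C)(C)C(C)(C)C)c2ccc(OCc3ccccc3)c(OC)c2)ccc1OCc1ccccc1 | intermediate
13 | (2S)-2-[(S)-Ar(TBSO)methyl]-3-[(S)-Ar(TBSO)methyl]but-3-en-1-ol | COc1cc([C@@H](O[Si](C)(C)C(C)(C)C)[C@H](CO)C(=C)[C@H](O[Si](C)(C)C(C)(C)C)c2ccc(OCc3ccccc3)c(OC)c2)ccc1OCc1ccccc1 | intermediate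
14 | (2S)-2-[(S)-Ar(TBSO)methyl]-3-[(S)-Ar(TBSO)methyl]but-3-en-1-yl methanesulfonate | COc1cc([C@@H](O[Si](C)(C)C(C)(C)C)[C@H](COS(C)(=O)=O)C(=C)[C@H](O[Si](C)(C)C(C)(C)C)c2ccc(OCc3ccccc3)c(OC)c2)ccc1OCc1ccccc1 | intermediate
15 | (2S)-2-[(S)-Ar(hydroxy)methyl]-3-[(S)-Ar(hydroxy)methyl]but-3-en-1-yl methanesulfonate | COc1cc([C@@H](O)[C@H](COS(C)(=O)=O)C(=C)[C@H](O)c2ccc(OCc3ccccc3)c(OC)c2)ccc1OCc1ccccc1 | intermediate
16 | (S)-[4-(benzyloxy)-3-methoxyphenyl]{(3S,5S)-5-[4-(benzyloxy)-3-methoxyphenyl]-4-methylideneoxolan-3-yl}methanol | COc1cc([C@@H](O)[C@@H]2CO[C@H](c3ccc(OCc4ccccc4)c(OC)c3)C2=C)ccc1OCc1ccccc1 | intermediate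
17 | adduct of 16 carrying 9-BBN on C9 and on O–C7' | COc1cc([C@@H](OB2C3CCCC2CCC3)[C@@H]2CO[C@H](c3ccc(OCc4ccccc4)c(OC)c3)[C@@H]2CB2C3CCCC2CCC3)ccc1OCc1ccccc1 | intermediate
18 | (S)-[4-(benzyloxy)-3-methoxyphenyl]{(3S,4S,5S)-5-[4-(benzyloxy)-3-methoxyphenyl]-4-(hydroxymethyl)oxolan-3-yl}methanol | COc1cc([C@@H](O)[C@@H]2CO[C@H](c3ccc(OCc4ccccc4)c(OC)c3)[C@@H]2CO)ccc1OCc1ccccc1 | intermediate
19 | (S)-(4-hydroxy-3-methoxyphenyl)[(3S,4S,5S)-5-(4-hydroxy-3-methoxyphenyl)-4-(hydroxymethyl)oxolan-3-yl]methanol | COc1cc([C@@H](O)[C@@H]2CO[C@H](c3ccc(O)c(OC)c3)[C@@H]2CO)ccc1O | target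

Total step count: 11. Longest linear sequence: 11 steps, from 1 to 19.

**Steps most likely to fail**

**Step 7.** The mono-adduct 12 may take up a second 9-BBN about as fast as diene 11 takes up the first. The facial preference at C8' may also be eroded by the bulky alkenyl neighbour.

The fallback gives up the one-at-a-time use of the alkenes and works in two directions, setting out from 11.
- Excess 9-BBN followed by NaOH/H2O2 should give the C2-symmetric bis-silylated 1,4-diol F1.
- Ag2O and 2-(bromomethyl)naphthalene alkylate one of the two homotopic primary alcohols to give the mono(naphthalen-2-ylmethyl) ether F2. This blocks C9–OH, which would otherwise close on C9'.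
- MsCl/Et3N gives the mesylate F3.
- TBAF frees both carbinols, and O–C7 closes on C9' to give the all-cis naphthylmethyl-protected oxolane F4.
- Hydrogenolysis over Pd/C removes the naphthylmethyl group and both benzyl groups, and the route is rejoined at 19.

**Step 6.** The vinylcarbene flanked by two CH(OTBS)Ar groups may be captured too slowly by ethylene. The catalyst would then decay and 9 would be recovered.

The fallback replaces the propargylic group with the smaller acetate, for which this metathesis is best documented, and sets out from 8.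
- TBAF gives the ynediol F5.
- Ac2O/pyridine gives the ynediol diacetate F6.
- RuCl2(H2IMes)(PCy3)(=CHPh) under ethylene gives the diene diacetate F7.
- K2CO3/MeOH gives the dienediol F8.
- TBSOTf/2,6-lutidine rejoins the route at 11.

**Step 9.** The alkoxide at C7' may expel the 1,3-related mesylate with cleavage of C7'–C8' (fragmentation). Basic fluoride may also cause elimination back to a diene. Either process would compete with ring closure.

The fallback avoids alkoxides altogether and sets out from 13.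
- TBAF gives the triol F9.
- A Mitsunobu cyclodehydration (PPh3, DIAD, THF, 0 °C) activates the primary C9' hydroxyl as its oxyphosphonium salt.
- The neutral C7 hydroxyl then closes the ring with retention at C7, and the route is rejoined at 16.

**Further compounds**

F1 | step 7 | (2S,3S)-2,3-bis[(S)-Ar(TBSO)methyl]butane-1,4-diol | COc1cc([C@@H](O[Si](C)(C)C(C)(C)C)[C@H](CO)[C@@H](CO)[C@H](O[Si](C)(C)C(C)(C)C)c2ccc(OCc3ccccc3)c(OC)c2)ccc1OCc1ccccc1
F2 | step 7 | (2S,3S)-2,3-bis[(S)-Ar(TBSO)methyl]-4-(naphthalen-2-ylmethoxy)butan-1-ol | COc1cc([C@@H](O[Si](C)(C)C(C)(C)C)[C@H](CO)[C@@H](COCc2ccc3ccccc3c2)[C@H](O[Si](C)(C)C(C)(C)C)c2ccc(OCc3ccccc3)c(OC)c2)ccc1OCc1ccccc1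
F3 | step 7 | (2S,3S)-2,3-bis[(S)-Ar(TBSO)methyl]-4-(naphthalen-2-ylmethoxy)butyl methanesulfonate | COc1cc([C@@H](O[Si](C)(C)C(C)(C)C)[C@H](COS(C)(=O)=O)[C@@H](COCc2ccc3ccccc3c2)[C@H](O[Si](C)(C)C(C)(C)C)c2ccc(OCc3ccccc3)c(OC)c2)ccc1OCc1ccccc1
F4 | step 7 | (S)-Ar{(3S,4S,5S)-5-Ar-4-[(naphthalen-2-ylmethoxy)methyl]oxolan-3-yl}methanol | COc1cc([C@@H](O)[C@@H]2CO[C@H](c3ccc(OCc4ccccc4)c(OC)c3)[C@@H]2COCc2ccc3ccccc3c2)ccc1OCc1ccccc1
F5 | step 6 | (1R,4R)-1,4-bis[4-(benzyloxy)-3-methoxyphenyl]but-2-yne-1,4-diol | COc1cc([C@@H](O)C#C[C@H](O)c2ccc(OCc3ccccc3)c(OC)c2)ccc1OCc1ccccc1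
F6 | step 6 | (1R,4R)-1,4-bis[4-(benzyloxy)-3-methoxyphenyl]but-2-yne-1,4-diyl diacetate | COc1cc([C@@H](OC(C)=O)C#C[C@H](OC(C)=O)c2ccc(OCc3ccccc3)c(OC)c2)ccc1OCc1ccccc1
F7 | step 6 | (1R,4R)-1,4-bis[4-(benzyloxy)-3-methoxyphenyl]-2,3-dimethylidenebutane-1,4-diyl diacetate | COc1cc([C@@H](OC(C)=O)C(=C)C(=C)[C@H](OC(C)=O)c2ccc(OCc3ccccc3)c(OC)c2)ccc1OCc1ccccc1
F8 | step 6 | (1R,4R)-1,4-bis[4-(benzyloxy)-3-methoxyphenyl]-2,3-dimethylidenebutane-1,4-diol | COc1cc([C@@H](O)C(=C)C(=C)[C@H](O)c2ccc(OCc3ccccc3)c(OC)c2)ccc1OCc1ccccc1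
F9 | step 9 | (2S)-2-[(S)-Ar(hydroxy)methyl]-3-[(S)-Ar(hydroxy)methyl]but-3-en-1-ol | COc1cc([C@@H](O)[C@H](CO)C(=C)[C@H](O)c2ccc(OCc3ccccc3)c(OC)c2)ccc1OCc1ccccc1
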